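The constants used here come from no measurement; the rest is arithmetic.

The target, counted with its crystals, is the curve I watch in this flask, and I draw it before the run.

substrate 0.80 M; gas phase 86 mM (held); time 2.5 h

    gas phase ⇌ dissolved gas, rate k1*(csat - [dissolved gas]) (k1 = 0.0196 s⁻¹, csat = 86 mM)
    substrate + dissolved gas → target (k2 = 0.128 M⁻¹ s⁻¹)
    substrate → side product (k3 = 6.32 × 10⁻⁴ s⁻¹)
    crystals ⇌ target, rate k4*(cs4 - [target]) while solid is left; crystals form when [target] > cs4 (cs4 = 0.13 M, k4 = 0.0148 s⁻¹)
    dissolved gas → decomposition product (k5 = 4.71 × 10⁻⁷ s⁻¹)
    2 substrate → homo dimer (k6 = 0.0108 M⁻¹ s⁻¹)

- target and crystals together at 2.5 h, in percent of the substrate charged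
- concentration of dissolved gas in solution at 2.5 h, in percent of saturation

- percentages count the substrate that a species holds: one homo dimer counts as two
- target is meant together with its crystals
- a doubled species enters its step squared and goes two at a time
- solid, in amounts per volume of the solution: crystals
- at the start none of the gas is dissolved
- run time (flask): 2.5 h

The curve starts flat, with no gas dissolved, and bends upward within about 8.20 s, the relaxation time of dissolved gas at the charge. Its slope then stays under the transfer ceiling k1·csat, 0.126 min⁻¹ of the charge. Step 2 is transfer-limited (zero order in substrate) above 19.1% of the charge, where k2[substrate] equals k1, and pseudo-first-order below it. Dimerisation is second order, and at the charge it consumes substrate faster than transfer can supply gas, with a first half-life of 57.9 s.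

So I set the two consumption rates equal, leaving out the side step, which is slower than transfer at that level. This gives the parting level 26.6% of the charge, the substrate level at which, with dissolved gas at its steady value, target formation and dimerisation run equally fast. Above it dimerisation leads; below it the target step leads. By dimerisation alone the substrate reaches this level at about 2.66 min, which is where I expect the target curve to bend over toward a plateau near that same fraction. Crystals only move target between forms. As the substrate falls, dissolved gas should climb back toward saturation, since decomposition is much slower than transfer.

The forecast gives 31.5% and 100%, reckoning “the yield from the competition between gas-limited target formation and dimerisation”. Its yield stands above my figure.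

The flask gives 31.1% and >99.9%, so the forecast holds. Half of the dimer turnover is done by 0.475 min, half of the target turnover only by 2.19 min, and the flask ends with 63.5% as homo dimer. The yield lies 4.5 percentage points above the parting level.

In the neighbour flask with 0.20 M of substrate, the same level is 107% of its charge, so the target step leads once dissolved gas has built up. That flask gives 65.0% target against 27.5% homo dimer.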